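## Retrosynthetic overview

1. Endgame: both silyl ethers come off last. Before that the dihydropyran ring is closed at O1–C8a by palladium-catalysed intramolecular aryl etherification of a tertiary alcohol with an aryl chloride. It is the only ring formed in the route and is made after the key step; the benzene ring is bought.
2. Key disconnection C2–C1': a one-pot lithiation–borylation–oxidation joins a lithiated (S)-4-arylbutan-2-yl 2,4,6-triisopropylbenzoate (C2 as carbenoid) with the complete side chain as its C1' neopentyl glycol boronic ester. Boron acts as a temporary one-atom tether between C2 and C1' and is finally replaced by the C2 oxygen.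
3. Enabling feature: C2 of the dihydropyran ring is a tertiary ether carbon carrying O1, a methyl group and two unbranched CH2 groups (C3 and C1'). It can therefore be traced to a secondary carbinol carbon (C2–H acidified, then vacated, by an ester oxygen) plus a primary alkylboron group. O1 sits on C8a para to the C6 oxygen, so a para-chlorophenol can supply the arene.
4. Aryl half: 4-chloro-3,5-dimethylphenol (chlorine = future C8a) is silylated, brominated at one methyl group (future C4) and added as its Grignard reagent to (R)-propylene oxide (C3, C2 and the 2-methyl group). Mitsunobu inversion gives the (S)-benzoate.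
5. Side-chain half: geranyl acetate → allylic oxidation of the (E)-methyl group (C9') → catalytic asymmetric allylboration (9'R) → cross-metathesis to the prenyl end → one-carbon extension and terminal hydroboration to put boron on C1'.

Key step: step 14

Remark: the chroman is numbered O1, C2–C8a and the side chain C1'–C12'. The SMILES is read as (2R,9'R) with 3'E and 7'E double bonds. All reagents named are assumed to be commercially available.

## Route

Step 1
Reactants: 1 geranyl acetate [(2E)-3,7-dimethylocta-2,6-dien-1-yl acetate]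
Product: 2 (2E,6E)-8-hydroxy-3,7-dimethylocta-2,6-dien-1-yl acetate
Conditions: SeO2 (cat.), tBuOOH, salicylic acid (cat.), CH2Cl2, rt
Reagents that add atoms: tert-butyl hydroperoxide, CC(C)(C)OO (net source of the new oxygen; SeO2, O=[Se]=O, is the oxygen-transfer catalyst)
Why: Riley oxidation (ene reaction followed by a [2,3]-sigmatropic shift) is known to oxidise the (E)-methyl group of the electron-richer terminal alkene of geranyl esters selectively, which places oxygen on the future C9' and keeps both E double bonds.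

Step 2
Reactants: 2 (2E,6E)-8-hydroxy-3,7-dimethylocta-2,6-dien-1-yl acetate
Product: 3 (2E,6E)-3,7-dimethyl-8-oxoocta-2,6-dien-1-yl acetate
Conditions: MnO2, CH2Cl2, rt
Reagents that add atoms: none
Why: MnO2 oxidises allylic alcohols selectively to enals without touching the acetate or the alkene geometry.

Step 3
Reactants: 3 (2E,6E)-3,7-dimethyl-8-oxoocta-2,6-dien-1-yl acetate
Product: 5 (2E,6E,8R)-8-hydroxy-3,7-dimethylundeca-2,6,10-trien-1-yl acetate, via O-pinacolboryl ether 4 (not isolated)
Conditions: allylB(pin), (R)-TRIP [(R)-3,3'-bis(2,4,6-triisopropylphenyl)-1,1'-binaphthyl-2,2'-diyl hydrogen phosphate] (5 mol %), toluene, −30 °C; aqueous work-up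
Reagents that add atoms: allylboronic acid pinacol ester, C=CCB1OC(C)(C)C(C)(C)O1 (allyl group; the boryl group stays only in 4)
Why: Chiral phosphoric acid-catalysed allylboration passes through a closed six-membered chair transition state in which the (R)-acid is expected to expose the Re face of the enal, so that C9' is set as R while the acetate and the trisubstituted alkenes stay inert.

Step 4
Reactants: 5 (2E,6E,8R)-8-hydroxy-3,7-dimethylundeca-2,6,10-trien-1-yl acetate
Product: 6 (2E,6E,8R)-8-(tert-butyldimethylsilyloxy)-3,7-dimethylundeca-2,6,10-trien-1-yl acetate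
Conditions: TBSCl, imidazole, DMF, rt
Reagents that add atoms: tert-butyldimethylsilyl chloride, CC(C)(C)[Si](C)(C)Cl
Why: Standard silylation of a secondary alcohol protects the C9' hydroxyl against the organometallic steps to come.

Step 5
Reactants: 6 (2E,6E,8R)-8-(tert-butyldimethylsilyloxy)-3,7-dimethylundeca-2,6,10-trien-1-yl acetate
Product: 7 (2E,6E,8R)-8-(tert-butyldimethylsilyloxy)-3,7,11-trimethyldodeca-2,6,10-trien-1-yl acetate
Conditions: 2-methyl-2-butene (excess), second-generation Grubbs catalyst (3 mol %), CH2Cl2, 40 °C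
Reagents that add atoms: 2-methyl-2-butene, CC=C(C)C
Why: Olefin cross-metathesis should turn the monosubstituted terminal alkene into the prenyl terminus, because the ruthenium carbene initiates only on the unhindered vinyl group and leaves the two trisubstituted alkenes (one shielded by the silyloxy group, one next to the acetate) untouched.

Step 6
Reactants: 7 (2E,6E,8R)-8-(tert-butyldimethylsilyloxy)-3,7,11-trimethyldodeca-2,6,10-trien-1-yl acetate
Product: 8 (2E,6E,8R)-8-(tert-butyldimethylsilyloxy)-3,7,11-trimethyldodeca-2,6,10-trien-1-ol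
Conditions: K2CO3 (cat.), MeOH, 0 °C to rt
Reagents that add atoms: none
Why: Base-catalysed methanolysis removes the acetate without affecting the silyl ether or the alkenes.

Step 7
Reactants: 8 (2E,6E,8R)-8-(tert-butyldimethylsilyloxy)-3,7,11-trimethyldodeca-2,6,10-trien-1-ol
Product: 9 (2E,6E,8R)-8-(tert-butyldimethylsilyloxy)-3,7,11-trimethyldodeca-2,6,10-trienal
Conditions: MnO2, CH2Cl2, rt
Reagents that add atoms: none
Why: MnO2 oxidation of the primary allylic alcohol gives the (2E)-enal under neutral conditions without over-oxidation or E/Z isomerisation.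

Step 8
Reactants: 9 (2E,6E,8R)-8-(tert-butyldimethylsilyloxy)-3,7,11-trimethyldodeca-2,6,10-trienal
Product: 10 (3E,7E,9R)-9-(tert-butyldimethylsilyloxy)-4,8,12-trimethyltrideca-1,3,7,11-tetraene
Conditions: Ph3PCH3Br, KOtBu, THF, 0 °C to rt
Reagents that add atoms: methyltriphenylphosphonium bromide, C[P+](c1ccccc1)(c1ccccc1)c1ccccc1.[Br-]
Why: Wittig methylenation of the enal gives the terminal 1,3-diene and adds the carbon that becomes C1', and the unstabilised ylide does not isomerise the 3'E double bond at low temperature.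

Step 9
Reactants: 10 (3E,7E,9R)-9-(tert-butyldimethylsilyloxy)-4,8,12-trimethyltrideca-1,3,7,11-tetraene
Product: 13 2-[(3E,7E,9R)-9-(tert-butyldimethylsilyloxy)-4,8,12-trimethyltrideca-3,7,11-trien-1-yl]-5,5-dimethyl-1,3,2-dioxaborinane, via bis(isopinocampheyl)borane adduct 11 (not isolated), via diethyl boronate 12 (not isolated)
Conditions: (−)-Ipc2BH, THF, 0 °C; then CH3CHO (excess), 0 °C to rt; then neopentyl glycol, rt
Reagents that add atoms: (−)-diisopinocampheylborane, B([C@@H]1C[C@@H]2C[C@H]([C@H]1C)C2(C)C)[C@@H]1C[C@@H]2C[C@H]([C@H]1C)C2(C)C (boron); neopentyl glycol, OCC(C)(C)CO; acetaldehyde, CC=O (ethoxy groups of 12 only)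
Why: The bulky dialkylborane hydroborates only the monosubstituted terminal alkene of the diene in the anti-Markovnikov sense (boron on C1'), acetaldehyde then expels both isopinocampheyl groups as α-pinene by β-hydride transfer, and transesterification with neopentyl glycol gives the unhindered cyclic boronic ester needed in step 14 (the chirality of the borane plays no role).

Step 10
Reactants: 14 4-chloro-3,5-dimethylphenol
Product: 15 (4-chloro-3,5-dimethylphenoxy)triisopropylsilane
Conditions: TIPSCl, imidazole, DMF, rt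
Reagents that add atoms: triisopropylsilyl chloride, CC(C)[Si](Cl)(C(C)C)C(C)C
Why: Silylation of the phenol with the bulky triisopropylsilyl group gives an ether that withstands radical bromination, Grignard formation and sBuLi and does not direct ortho-metalation.

Step 11
Reactants: 15 (4-chloro-3,5-dimethylphenoxy)triisopropylsilane
Product: 16 [3-(bromomethyl)-4-chloro-5-methylphenoxy]triisopropylsilane
Conditions: NBS (1.0 equiv), AIBN (cat.), PhCF3, 80 °C
Reagents that add atoms: N-bromosuccinimide, O=C1CCC(=O)N1Br
Why: Wohl–Ziegler benzylic bromination under radical conditions attacks one of the two equivalent methyl groups, so mono-bromination at limited conversion gives a single constitutional isomer, while the ring positions are shielded by the flanking silyloxy and methyl groups.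

Step 12
Reactants: 16 [3-(bromomethyl)-4-chloro-5-methylphenoxy]triisopropylsilane; 17 (R)-propylene oxide [(2R)-2-methyloxirane]
Product: 19 (2R)-4-[2-chloro-3-methyl-5-(triisopropylsilyloxy)phenyl]butan-2-ol, via benzylic Grignard reagent 18 (not isolated)
Conditions: Mg turnings, 2-MeTHF, 0 °C; then CuI (10 mol %), 17, −30 to 0 °C; aq. NH4Cl
Reagents that add atoms: magnesium, [Mg] (held only in intermediate 18)
Why: The benzylic Grignard reagent, formed in 2-MeTHF to suppress Wurtz coupling, opens the epoxide at its CH2 group under CuI catalysis (SN2), so the stereocentre of (R)-propylene oxide is carried over unchanged as the (R)-carbinol.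

Step 13
Reactants: 19 (2R)-4-[2-chloro-3-methyl-5-(triisopropylsilyloxy)phenyl]butan-2-ol
Product: 20 (2S)-4-[2-chloro-3-methyl-5-(triisopropylsilyloxy)phenyl]butan-2-yl 2,4,6-triisopropylbenzoate
Conditions: 2,4,6-triisopropylbenzoic acid, PPh3, DIAD, THF, 0 °C to rt
Reagents that add atoms: 2,4,6-triisopropylbenzoic acid, CC(C)c1cc(C(C)C)c(C(=O)O)c(C(C)C)c1
Why: The Mitsunobu reaction esterifies the secondary alcohol with clean SN2 inversion and so gives the (S)-configured hindered benzoate, whose bulk later blocks attack of sBuLi at the carbonyl group.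

Step 14
Reactants: 20 (2S)-4-[2-chloro-3-methyl-5-(triisopropylsilyloxy)phenyl]butan-2-yl 2,4,6-triisopropylbenzoate; 13 2-[(3E,7E,9R)-9-(tert-butyldimethylsilyloxy)-4,8,12-trimethyltrideca-3,7,11-trien-1-yl]-5,5-dimethyl-1,3,2-dioxaborinane
Product: 24 (3R,6E,10E,12R)-12-(tert-butyldimethylsilyloxy)-1-[2-chloro-3-methyl-5-(triisopropylsilyloxy)phenyl]-3,7,11,15-tetramethylhexadeca-6,10,14-trien-3-ol, via lithiated benzoate 21 (not isolated), via lithium boronate complex 22 (not isolated), via tertiary boronic ester 23 (not isolated)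
Conditions: 20 (1.5 equiv), sBuLi (1.4 equiv), TMEDA (6 equiv), cyclopentyl methyl ether, −60 °C; then 13 (1.0 equiv), −60 °C to 50 °C; then NaOH, H2O2, THF/H2O, 0 °C
Reagents that add atoms: hydrogen peroxide, OO (oxygen of the C2 hydroxyl); sec-butyllithium, CCC(C)[Li] (lithium of 21 and 22 only)
Why: sBuLi/TMEDA, guided by the benzoate carbonyl, removes the C2–H of 20 with retention to give the configurationally stable α-oxy organolithium 21, which the unhindered neopentyl glycol boronic ester 13 traps at boron with retention to give boronate complex 22, so that boron becomes a one-atom tether holding C2 and C1' together. On warming, C1' shifts from boron to C2 anti to the departing 2,4,6-triisopropylbenzoate (stereoinvertive 1,2-metallate rearrangement), which makes the C2–C1' bond and the fully substituted centre in tertiary boronic ester 23, and alkaline H2O2 then exchanges boron for hydroxyl with retention to give 24. The closest known reaction type is the lithiation–borylation–oxidation of secondary dialkyl 2,4,6-triisopropylbenzoates (4-arylbutan-2-yl esters included) with primary alkyl neopentyl glycol boronic esters to give tertiary alcohols. No ring is closed in this step, so no mode of ring closure applies; the dihydropyran ring follows in step 15. The only new stereocentre, C2, is controlled by the (S)-carbinol centre of 20 alone: retention (lithiation), retention (borylation), inversion (migration) and retention (oxidation) should translate (S)-20 into (R)-24 without loss of enantiopurity. The step needs deprotonation at C2 in preference to arene metalation, benzylic deprotonation and chlorine–lithium exchange, and carbon in preference to oxygen migration; the directing ester, the absence of a hydrogen ortho to chlorine, the poorly directing bulky silyl ether, the inertness of an aryl chloride (unlike a bromide) toward sBuLi at −60 °C and the good migratory aptitude of a primary alkyl group should secure this.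

Step 15
Reactants: 24 (3R,6E,10E,12R)-12-(tert-butyldimethylsilyloxy)-1-[2-chloro-3-methyl-5-(triisopropylsilyloxy)phenyl]-3,7,11,15-tetramethylhexadeca-6,10,14-trien-3-ol
Product: 25 (2R)-2-[(3E,7E,9R)-9-(tert-butyldimethylsilyloxy)-4,8,12-trimethyltrideca-3,7,11-trien-1-yl]-2,8-dimethyl-6-(triisopropylsilyloxy)chromane
Conditions: Pd(OAc)2 (5 mol %), 2-di-tert-butylphosphino-2',4',6'-triisopropylbiphenyl (10 mol %), Cs2CO3, toluene, 90 °C
Reagents that add atoms: none
Why: Intramolecular Buchwald–Hartwig-type etherification (oxidative addition of the aryl chloride to zerovalent palladium, alkoxide exchange, C–O reductive elimination) closes the six-membered dihydropyran ring; the tertiary alkoxide cannot undergo β-hydride elimination and C2 is not touched, so its configuration is kept.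

Step 16
Reactants: 25 (2R)-2-[(3E,7E,9R)-9-(tert-butyldimethylsilyloxy)-4,8,12-trimethyltrideca-3,7,11-trien-1-yl]-2,8-dimethyl-6-(triisopropylsilyloxy)chromane
Product: 26 sargachromanol C [(2R)-2-[(3E,7E,9R)-9-hydroxy-4,8,12-trimethyltrideca-3,7,11-trien-1-yl]-2,8-dimethylchroman-6-ol]
Conditions: TBAF, AcOH (buffer), degassed THF, 0 °C to rt
Reagents that add atoms: none
Why: Fluoride cleaves the aryl triisopropylsilyl ether and the alkyl tert-butyldimethylsilyl ether in one operation under buffered conditions that spare the allylic alcohol, the alkenes and the oxidation-prone chromanol.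

## Compound list

1 | geranyl acetate | CC(C)=CCC/C(C)=C/COC(C)=O | starting material
2 | (2E,6E)-8-hydroxy-3,7-dimethylocta-2,6-dien-1-yl acetate | OC/C(C)=C/CC/C(C)=C/COC(C)=O | intermediate
3 | (2E,6E)-3,7-dimethyl-8-oxoocta-2,6-dien-1-yl acetate | O=C/C(C)=C/CC/C(C)=C/COC(C)=O | intermediate
4 | (2E,6E,8R)-3,7-dimethyl-8-[(4,4,5,5-tetramethyl-1,3,2-dioxaborolan-2-yl)oxy]undeca-2,6,10-trien-1-yl acetate | C=CC[C@@H](OB1OC(C)(C)C(C)(C)O1)/C(C)=C/CC/C(C)=C/COC(C)=O | intermediate
5 | (2E,6E,8R)-8-hydroxy-3,7-dimethylundeca-2,6,10-trien-1-yl acetate | C=CC[C@@H](O)/C(C)=C/CC/C(C)=C/COC(C)=O | intermediate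
6 | (2E,6E,8R)-8-(tert-butyldimethylsilyloxy)-3,7-dimethylundeca-2,6,10-trien-1-yl acetate | C=CC[C@@H](O[Si](C)(C)C(C)(C)C)/C(C)=C/CC/C(C)=C/COC(C)=O | intermediate
7 | (2E,6E,8R)-8-(tert-butyldimethylsilyloxy)-3,7,11-trimethyldodeca-2,6,10-trien-1-yl acetate | CC(C)=CC[C@@H](O[Si](C)(C)C(C)(C)C)/C(C)=C/CC/C(C)=C/COC(C)=O | intermediate
8 | (2E,6E,8R)-8-(tert-butyldimethylsilyloxy)-3,7,11-trimethyldodeca-2,6,10-trien-1-ol | CC(C)=CC[C@@H](O[Si](C)(C)C(C)(C)C)/C(C)=C/CC/C(C)=C/CO | intermediate
9 | (2E,6E,8R)-8-(tert-butyldimethylsilyloxy)-3,7,11-trimethyldodeca-2,6,10-trienal | CC(C)=CC[C@@H](O[Si](C)(C)C(C)(C)C)/C(C)=C/CC/C(C)=C/C=O | intermediate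
10 | (3E,7E,9R)-9-(tert-butyldimethylsilyloxy)-4,8,12-trimethyltrideca-1,3,7,11-tetraene | CC(C)=CC[C@@H](O[Si](C)(C)C(C)(C)C)/C(C)=C/CC/C(C)=C/C=C | intermediate
11 | [(3E,7E,9R)-9-(tert-butyldimethylsilyloxy)-4,8,12-trimethyltrideca-3,7,11-trien-1-yl]bis(isopinocampheyl)borane (isopinocampheyl groups from (+)-α-pinene) | CC(C)=CC[C@@H](O[Si](C)(C)C(C)(C)C)/C(C)=C/CC/C(C)=C/CCB([C@@H]1C[C@@H]2C[C@H]([C@H]1C)C2(C)C)[C@@H]1C[C@@H]2C[C@H]([C@H]1C)C2(C)C | intermediate
12 | diethyl [(3E,7E,9R)-9-(tert-butyldimethylsilyloxy)-4,8,12-trimethyltrideca-3,7,11-trien-1-yl]boronate | CC(C)=CC[C@@H](O[Si](C)(C)C(C)(C)C)/C(C)=C/CC/C(C)=C/CCB(OCC)OCC | intermediate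
13 | 2-[(3E,7E,9R)-9-(tert-butyldimethylsilyloxy)-4,8,12-trimethyltrideca-3,7,11-trien-1-yl]-5,5-dimethyl-1,3,2-dioxaborinane | CC(C)=CC[C@@H](O[Si](C)(C)C(C)(C)C)/C(C)=C/CC/C(C)=C/CCB1OCC(C)(C)CO1 | intermediate
14 | 4-chloro-3,5-dimethylphenol | Cc1cc(O)cc(C)c1Cl | starting material
15 | (4-chloro-3,5-dimethylphenoxy)triisopropylsilane | Cc1cc(O[Si](C(C)C)(C(C)C)C(C)C)cc(C)c1Cl | intermediate
16 | [3-(bromomethyl)-4-chloro-5-methylphenoxy]triisopropylsilane | BrCc1cc(O[Si](C(C)C)(C(C)C)C(C)C)cc(C)c1Cl | intermediate
17 | (R)-propylene oxide | C[C@@H]1CO1 | starting material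
18 | [2-chloro-3-methyl-5-(triisopropylsilyloxy)benzyl]magnesium bromide | Br[Mg]Cc1cc(O[Si](C(C)C)(C(C)C)C(C)C)cc(C)c1Cl | intermediate
19 | (2R)-4-[2-chloro-3-methyl-5-(triisopropylsilyloxy)phenyl]butan-2-ol | C[C@@H](O)CCc1cc(O[Si](C(C)C)(C(C)C)C(C)C)cc(C)c1Cl | intermediate
20 | (2S)-4-[2-chloro-3-methyl-5-(triisopropylsilyloxy)phenyl]butan-2-yl 2,4,6-triisopropylbenzoate | C[C@H](OC(=O)c1c(C(C)C)cc(C(C)C)cc1C(C)C)CCc1cc(O[Si](C(C)C)(C(C)C)C(C)C)cc(C)c1Cl | intermediate
21 | C2-lithiated benzoate (lithium in the place of the C2 hydrogen of 20, configuration retained) | C[C@]([Li])(OC(=O)c1c(C(C)C)cc(C(C)C)cc1C(C)C)CCc1cc(O[Si](C(C)C)(C(C)C)C(C)C)cc(C)c1Cl | intermediate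
22 | lithium boronate complex (boron bonded to C2, to C1' and to the neopentyl glycol oxygens; benzoate still on C2) | [Li+].CC(C)=CC[C@@H](O[Si](C)(C)C(C)(C)C)/C(C)=C/CC/C(C)=C/CC[B-]1(OCC(C)(C)CO1)[C@@](C)(OC(=O)c1c(C(C)C)cc(C(C)C)cc1C(C)C)CCc1cc(O[Si](C(C)C)(C(C)C)C(C)C)cc(C)c1Cl | intermediate
23 | tertiary neopentyl glycol boronic ester (boron on C2 in the place of the later hydroxyl of 24) | CC(C)=CC[C@@H](O[Si](C)(C)C(C)(C)C)/C(C)=C/CC/C(C)=C/CC[C@](B1OCC(C)(C)CO1)(C)CCc1cc(O[Si](C(C)C)(C(C)C)C(C)C)cc(C)c1Cl | intermediate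
24 | (3R,6E,10E,12R)-12-(tert-butyldimethylsilyloxy)-1-[2-chloro-3-methyl-5-(triisopropylsilyloxy)phenyl]-3,7,11,15-tetramethylhexadeca-6,10,14-trien-3-ol | CC(C)=CC[C@@H](O[Si](C)(C)C(C)(C)C)/C(C)=C/CC/C(C)=C/CC[C@](O)(C)CCc1cc(O[Si](C(C)C)(C(C)C)C(C)C)cc(C)c1Cl | intermediate
25 | (2R)-2-[(3E,7E,9R)-9-(tert-butyldimethylsilyloxy)-4,8,12-trimethyltrideca-3,7,11-trien-1-yl]-2,8-dimethyl-6-(triisopropylsilyloxy)chromane | CC(C)=CC[C@@H](O[Si](C)(C)C(C)(C)C)/C(C)=C/CC/C(C)=C/CC[C@]1(C)CCc2cc(O[Si](C(C)C)(C(C)C)C(C)C)cc(C)c2O1 | intermediate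
26 | sargachromanol C | CC(C)=CC[C@@H](O)/C(C)=C/CC/C(C)=C/CC[C@]1(C)CCc2cc(O)cc(C)c2O1 | target

## Step count and risks

Total: 16 steps (fallbacks not counted). Longest linear sequence: 12 steps (steps 1–9, then 14–16).

**Step 14 (key step).** Metalation may go astray (arene or benzylic deprotonation, slow removal of the hindered C2–H), or the crowded boronate complex may form reversibly and fail to rearrange. The fallback keeps the C2–C1' disconnection but replaces the carbenoid by the alkylation of a chiral lactate enolate (self-regeneration of the stereocentre through a temporary acetal ring). It sets out from tetraene 10 and bromide 16 and comes back at 24.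
- Tetraene 10 would be hydroborated at its terminal alkene with disiamylborane and oxidised (NaOH, H2O2) to the homoallylic alcohol F1.
- I2, PPh3 and imidazole would convert this into the primary iodide F2.
- The lithium enolate (LDA, THF/DMPU, −78 °C) of (2S,5S)-2-tert-butyl-5-methyl-1,3-dioxolan-4-one, the pivalaldehyde acetal of (S)-lactic acid, would be alkylated by F2 on the face opposite to the tert-butyl group to give the dioxolanone F3.
- LiAlH4 would reduce this to the diol F4.
- Selective tosylation of the primary hydroxyl would give the tosylate F5, and K2CO3 in MeOH would close the epoxide F6.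
- CuI-catalysed opening of F6 at its CH2 group by Grignard reagent 18 (made from 16 as in step 12) would give 24.

**Step 15.** Oxidative addition of zerovalent palladium into the hindered, electron-rich aryl chloride may be slow, so that protodechlorination or catalyst decay wins. The fallback closes the O1–C8a bond oxidatively and not by cross-coupling. It sets out from 24 and comes back at 26.
- TBAF would remove both silyl groups of 24 to give the chlorophenol triol F7.
- PhI(OAc)2 (a trivalent iodine oxidant) in MeCN/MeOH at 0 °C would dearomatise the phenol. The tertiary hydroxyl should attack C8a, the chlorine-bearing carbon para to the phenol oxygen, closing the six-membered ring; chloride is lost and methanol is taken up to give the methoxy dienone ketal F8. The C2–O bond is never broken, so C2 keeps its configuration.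
- Ascorbic acid (or Zn, AcOH) would reduce this ketal with loss of methanol and re-aromatisation to 26, the known way in which 8a-alkoxy chromanone ketals of the vitamin E series return to 6-chromanols.

**Step 9.** A trisubstituted alkene may be hydroborated as well, or the second isopinocampheyl group may be removed incompletely. The fallback makes the C1'–B bond by borylation of a C1' halide. It sets out from 10 and comes back at 13.
- Tetraene 10 would be taken to the homoallylic alcohol F1 as described for step 14.
- CBr4 and PPh3 would convert it into the primary bromide F9.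
- CuI (cat.), PPh3, LiOMe and bis(neopentyl glycolato)diboron in DMF at rt would give 13.

Further compounds

F1 | step 14 | (3E,7E,9R)-9-(tert-butyldimethylsilyloxy)-4,8,12-trimethyltrideca-3,7,11-trien-1-ol | CC(C)=CC[C@@H](O[Si](C)(C)C(C)(C)C)/C(C)=C/CC/C(C)=C/CCO
F2 | step 14 | (3E,7E,9R)-9-(tert-butyldimethylsilyloxy)-1-iodo-4,8,12-trimethyltrideca-3,7,11-triene | CC(C)=CC[C@@H](O[Si](C)(C)C(C)(C)C)/C(C)=C/CC/C(C)=C/CCI
F3 | step 14 | (2S,5R)-2-tert-butyl-5-[(3E,7E,9R)-9-(tert-butyldimethylsilyloxy)-4,8,12-trimethyltrideca-3,7,11-trien-1-yl]-5-methyl-1,3-dioxolan-4-one | CC(C)=CC[C@@H](O[Si](C)(C)C(C)(C)C)/C(C)=C/CC/C(C)=C/CC[C@@]1(C)O[C@H](C(C)(C)C)OC1=O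
F4 | step 14 | (2R,5E,9E,11R)-11-(tert-butyldimethylsilyloxy)-2,6,10,14-tetramethylpentadeca-5,9,13-triene-1,2-diol | CC(C)=CC[C@@H](O[Si](C)(C)C(C)(C)C)/C(C)=C/CC/C(C)=C/CC[C@](O)(C)CO
F5 | step 14 | (2R,5E,9E,11R)-11-(tert-butyldimethylsilyloxy)-2-hydroxy-2,6,10,14-tetramethylpentadeca-5,9,13-trien-1-yl 4-methylbenzenesulfonate | CC(C)=CC[C@@H](O[Si](C)(C)C(C)(C)C)/C(C)=C/CC/C(C)=C/CC[C@](O)(C)COS(=O)(=O)c1ccc(C)cc1
F6 | step 14 | (2R)-2-[(3E,7E,9R)-9-(tert-butyldimethylsilyloxy)-4,8,12-trimethyltrideca-3,7,11-trien-1-yl]-2-methyloxirane | CC(C)=CC[C@@H](O[Si](C)(C)C(C)(C)C)/C(C)=C/CC/C(C)=C/CC[C@]1(C)CO1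
F7 | step 15 | (3R,6E,10E,12R)-1-(2-chloro-5-hydroxy-3-methylphenyl)-3,7,11,15-tetramethylhexadeca-6,10,14-triene-3,12-diol | CC(C)=CC[C@@H](O)/C(C)=C/CC/C(C)=C/CC[C@](O)(C)CCc1cc(O)cc(C)c1Cl
F8 | step 15 | (2R)-2-[(3E,7E,9R)-9-hydroxy-4,8,12-trimethyltrideca-3,7,11-trien-1-yl]-8a-methoxy-2,8-dimethyl-3,4-dihydro-2H-chromen-6(8aH)-one (either configuration at C8a) | CC(C)=CC[C@@H](O)/C(C)=C/CC/C(C)=C/CC[C@]1(C)CCC2=CC(=O)C=C(C)C2(OC)O1
F9 | step 9 | (3E,7E,9R)-1-bromo-9-(tert-butyldimethylsilyloxy)-4,8,12-trimethyltrideca-3,7,11-triene | CC(C)=CC[C@@H](O[Si](C)(C)C(C)(C)C)/C(C)=C/CC/C(C)=C/CCBr
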